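**Plan**
Numbering (terpenoid): C4 gem-dimethyl carbon, C5=C6 alkene, C8 the CHCH3, C9 the quaternary carbon, C10 the ring-fusion CH, C11 the benzylic carbon; ring A = C1–C5 and C10, ring B = C5–C10.
Retrosynthesis: the quinone C–N bond is cut first (isopentylamine), the hydroxyquinone is traced back to a tetramethoxyarene carrying an oxygen at C11, and ring B is then cut at C7–C8 and C9–C10.
Enabling feature: ring B is a cyclohexene (C5=C6) whose three contiguous stereocentres C8, C9 and C10 lie exactly where an α-methyl enone adds to a 1-vinylcyclohexene.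
Forward: ring A comes from ketone 1 as diene 4, the arene 5 is converted into enone 9, ring B closes in the Diels-Alder step, then C11 is deoxygenated and the arene becomes the 2-hydroxy-5-aminoquinone.
Stereochemistry: the cis C8/C9 methyl groups come from the E enone, C10 from the exo transition state, the absolute configuration from a chiral oxazaborolidinium Lewis acid; no later step touches these centres.

Key step: step 5

Assumption: the sense of induction with ketone 9 is taken to parallel that known for α-methyl enals, so the (R)-catalyst is written; should the other face prove shielded, the (S)-antipode is used with nothing else changed.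

**Step 1**
Reactants: 1 2,2-dimethylcyclohexanone
Product: 3 6,6-dimethylcyclohex-1-en-1-yl trifluoromethanesulfonate, via lithium 6,6-dimethylcyclohex-1-en-1-olate 2 (not isolated)
Conditions: LiN(iPr)2, THF, −78 °C; PhNTf2, −78 °C → rt; H2O
Reagents that add atoms: N-phenylbis(trifluoromethanesulfonimide), O=S(=O)(N(c1ccccc1)S(=O)(=O)C(F)(F)F)C(F)(F)F
Why: The ketone has only one enolisable position, so deprotonation and O-sulfonylation of the lithium enolate (enol triflate formation) can place the alkene only away from the gem-dimethyl carbon.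

**Step 2**
Reactants: 3 6,6-dimethylcyclohex-1-en-1-yl trifluoromethanesulfonate
Product: 4 6,6-dimethyl-1-vinylcyclohexene
Conditions: CH2=CHSnBu3, Pd(PPh3)4 (3 mol %), LiCl, THF, 65 °C
Reagents that add atoms: tributyl(vinyl)stannane, C=C[Sn](CCCC)(CCCC)CCCC
Why: Stille cross-coupling of a vinyl triflate with a vinylstannane under zerovalent palladium, with LiCl to assist turnover, should give the conjugated diene without moving the ring alkene.

**Step 3**
Reactants: 5 1,2,4,5-tetramethoxybenzene; 6 tiglaldehyde
Product: 8 (E)-2-methyl-1-(2,3,5,6-tetramethoxyphenyl)but-2-en-1-ol (racemic), via 2,3,5,6-tetramethoxyphenyllithium 7 (not isolated)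
Conditions: n-BuLi, TMEDA, THF, 0 °C; 6, −78 → 0 °C; H2O
Reagents that add atoms: none
Why: Directed ortho-lithiation at one of the two equivalent ring positions flanked by two methoxy groups, followed by 1,2-addition of the aryllithium to the enal, should give the allylic benzylic alcohol with the E alkene intact; its carbinol centre is racemic and is oxidised in step 4.

**Step 4**
Reactants: 8 (E)-2-methyl-1-(2,3,5,6-tetramethoxyphenyl)but-2-en-1-ol
Product: 9 (E)-2-methyl-1-(2,3,5,6-tetramethoxyphenyl)but-2-en-1-one
Conditions: MnO2, CH2Cl2, rt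
Reagents that add atoms: none
Why: MnO2 oxidation of an allylic and benzylic alcohol proceeds under neutral heterogeneous conditions, which should avoid ionisation of the doubly activated carbinol and keep the E geometry.

**Step 5**
Reactants: 4 6,6-dimethyl-1-vinylcyclohexene; 9 (E)-2-methyl-1-(2,3,5,6-tetramethoxyphenyl)but-2-en-1-one
Product: 10 [(1R,2S,8aR)-1,2,5,5-tetramethyl-1,2,3,5,6,7,8,8a-octahydronaphthalen-1-yl](2,3,5,6-tetramethoxyphenyl)methanone
Conditions: (R)-3,3-diphenyl-1-(o-tolyl)tetrahydro-1H,3H-pyrrolo[1,2-c][1,3,2]oxazaborole (20 mol %), HNTf2 (18 mol %), 4 (3 equiv), CH2Cl2, −40 → 0 °C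
Reagents that add atoms: none
Why: Proposed new method: the cationic boron of the protonated oxazaborolidine should bind the ketone oxygen of 9 and lower the enone LUMO, so that a concerted but asynchronous [4+2] cycloaddition with the s-cis diene 4 begins at the unhindered vinyl CH2 (C7–C8) and ends at C10–C9; the closest known reactions are the oxazaborolidinium-catalysed exo Diels-Alder additions of α-methyl enals such as tiglaldehyde and the exo additions of 1-vinylcyclohexenes to α-methyl aryl enones under achiral Lewis acids, whereas an α-methyl aryl ketone has not been shown with this chiral catalyst. Ring B is the only ring formed and closes as a cyclohexene (new alkene C5=C6) by intermolecular [4+2] cycloaddition, suprafacial on both partners. C8 and C9 are set relative to each other by the E geometry of 9, which makes their methyl groups cis. C10 is set relative to C9 by the exo transition state, in which the α-methyl group lies under the diene and the twisted, di-ortho-substituted aroyl group points away, so that C11 ends cis to H10. The absolute configuration is set by the catalyst, whose phenyl group is expected to cover the re face of the α-carbon C9 as it does with α-methyl enals, leaving the si face for C10 and giving the (1R,2S,8aR) ketone with the target's configuration at all three centres. The step needs ortho regiochemistry, exo selectivity and one enantioface: the first follows from the larger HOMO coefficient at C7 of the 1-substituted diene pairing with the enone β-carbon C8, the second from the α-methyl/aroyl pair, the third from the chiral boron Lewis acid.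

**Step 6**
Reactants: 10 [(1R,2S,8aR)-1,2,5,5-tetramethyl-1,2,3,5,6,7,8,8a-octahydronaphthalen-1-yl](2,3,5,6-tetramethoxyphenyl)methanone
Product: 11 [(1R,2S,8aR)-1,2,5,5-tetramethyl-1,2,3,5,6,7,8,8a-octahydronaphthalen-1-yl](2,3,5,6-tetramethoxyphenyl)methanol (mixture of C11 epimers)
Conditions: LiAlH4, THF, 0 → 65 °C; Na2SO4·10H2O
Reagents that add atoms: none
Why: Hydride reduction of a non-enolisable ketone with the small, strong donor LiAlH4 should reach the hindered carbonyl group; the new C11 carbinol centre forms without control and is removed in step 7, while C9 is quaternary and cannot epimerise.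

**Step 7**
Reactants: 11 [(1R,2S,8aR)-1,2,5,5-tetramethyl-1,2,3,5,6,7,8,8a-octahydronaphthalen-1-yl](2,3,5,6-tetramethoxyphenyl)methanol
Product: 12 1,2,4,5-tetramethoxy-3-{[(1R,2S,8aS)-1,2,5,5-tetramethyl-1,2,3,5,6,7,8,8a-octahydronaphthalen-1-yl]methyl}benzene
Conditions: Li, NH3 (l), THF, −78 → −33 °C; NH4Cl
Reagents that add atoms: none
Why: Dissolving-metal hydrogenolysis of a benzylic C–O bond, with NH4Cl as the proton source that frees the alcohol from its unreactive alkoxide, should remove the C11 oxygen while the isolated trisubstituted alkene and the electron-rich ring stay unreduced.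

**Step 8**
Reactants: 12 1,2,4,5-tetramethoxy-3-{[(1R,2S,8aS)-1,2,5,5-tetramethyl-1,2,3,5,6,7,8,8a-octahydronaphthalen-1-yl]methyl}benzene
Product: 13 2,5-dimethoxy-3-{[(1R,2S,8aS)-1,2,5,5-tetramethyl-1,2,3,5,6,7,8,8a-octahydronaphthalen-1-yl]methyl}cyclohexa-2,5-diene-1,4-dione
Conditions: (NH4)2Ce(NO3)6, MeCN/H2O, 0 °C
Reagents that add atoms: water, O
Why: Oxidative demethylation of a para-dimethoxyarene by tetravalent cerium should give the para-quinone, and because the ring is symmetric about the axis through the side chain both para pairs lead to the same 2,5-dimethoxyquinone, the arene being oxidised far more readily than the alkene.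

**Step 9**
Reactants: 13 2,5-dimethoxy-3-{[(1R,2S,8aS)-1,2,5,5-tetramethyl-1,2,3,5,6,7,8,8a-octahydronaphthalen-1-yl]methyl}cyclohexa-2,5-diene-1,4-dione
Product: 14 2-hydroxy-5-methoxy-3-{[(1R,2S,8aS)-1,2,5,5-tetramethyl-1,2,3,5,6,7,8,8a-octahydronaphthalen-1-yl]methyl}cyclohexa-2,5-diene-1,4-dione
Conditions: KOH, MeOH/H2O, rt; 1 M HCl to pH 3
Reagents that add atoms: potassium hydroxide, [K+].[OH-]
Why: Addition-elimination of hydroxide at a vinylogous ester carbon is known in this quinone class to exchange the methoxy group next to the side chain, which is twisted out of conjugation, and the vinylogous carboxylate formed resists a second hydrolysis.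

**Step 10**
Reactants: 14 2-hydroxy-5-methoxy-3-{[(1R,2S,8aS)-1,2,5,5-tetramethyl-1,2,3,5,6,7,8,8a-octahydronaphthalen-1-yl]methyl}cyclohexa-2,5-diene-1,4-dione; 15 isopentylamine
Product: 16 nakijiquinone M
Conditions: 15 (3 equiv), EtOH, rt; pH 4 buffer wash
Reagents that add atoms: none
Why: Addition-elimination of a primary amine at the remaining methoxy-bearing quinone carbon is the established conversion of 2-hydroxy-5-methoxyquinones into 5-amino-2-hydroxyquinones and leaves the remote stereocentres untouched.

**Compound list**
1 | 2,2-dimethylcyclohexanone | CC1(C)CCCCC1=O | starting material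
2 | lithium 6,6-dimethylcyclohex-1-en-1-olate (formed in the flask) | [Li]OC1=CCCCC1(C)C | intermediate
3 | 6,6-dimethylcyclohex-1-en-1-yl trifluoromethanesulfonate | CC1(C)CCCC=C1OS(=O)(=O)C(F)(F)F | intermediate
4 | 6,6-dimethyl-1-vinylcyclohexene | C=CC1=CCCCC1(C)C | intermediate
5 | 1,2,4,5-tetramethoxybenzene | COc1cc(OC)c(OC)cc1OC | starting material
6 | tiglaldehyde, (E)-2-methylbut-2-enal | C/C=C(\C)C=O | starting material
7 | 2,3,5,6-tetramethoxyphenyllithium (formed in the flask) | [Li]c1c(OC)c(OC)cc(OC)c1OC | intermediate
8 | (E)-2-methyl-1-(2,3,5,6-tetramethoxyphenyl)but-2-en-1-ol, racemic | C/C=C(\C)C(O)c1c(OC)c(OC)cc(OC)c1OC | intermediate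
9 | (E)-2-methyl-1-(2,3,5,6-tetramethoxyphenyl)but-2-en-1-one | C/C=C(\C)C(=O)c1c(OC)c(OC)cc(OC)c1OC | intermediate
10 | [(1R,2S,8aR)-1,2,5,5-tetramethyl-1,2,3,5,6,7,8,8a-octahydronaphthalen-1-yl](2,3,5,6-tetramethoxyphenyl)methanone | COc1cc(OC)c(OC)c(C(=O)[C@@]2(C)[C@@H]3CCCC(C)(C)C3=CC[C@@H]2C)c1OC | intermediate
11 | [(1R,2S,8aR)-1,2,5,5-tetramethyl-1,2,3,5,6,7,8,8a-octahydronaphthalen-1-yl](2,3,5,6-tetramethoxyphenyl)methanol, both C11 epimers | COc1cc(OC)c(OC)c(C(O)[C@@]2(C)[C@@H]3CCCC(C)(C)C3=CC[C@@H]2C)c1OC | intermediate
12 | 1,2,4,5-tetramethoxy-3-{[(1R,2S,8aS)-1,2,5,5-tetramethyl-1,2,3,5,6,7,8,8a-octahydronaphthalen-1-yl]methyl}benzene | COc1cc(OC)c(OC)c(C[C@@]2(C)[C@@H]3CCCC(C)(C)C3=CC[C@@H]2C)c1OC | intermediate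
13 | 2,5-dimethoxy-3-{[(1R,2S,8aS)-1,2,5,5-tetramethyl-1,2,3,5,6,7,8,8a-octahydronaphthalen-1-yl]methyl}cyclohexa-2,5-diene-1,4-dione | COC1=CC(=O)C(OC)=C(C[C@@]2(C)[C@@H]3CCCC(C)(C)C3=CC[C@@H]2C)C1=O | intermediate
14 | 2-hydroxy-5-methoxy-3-{[(1R,2S,8aS)-1,2,5,5-tetramethyl-1,2,3,5,6,7,8,8a-octahydronaphthalen-1-yl]methyl}cyclohexa-2,5-diene-1,4-dione | COC1=CC(=O)C(O)=C(C[C@@]2(C)[C@@H]3CCCC(C)(C)C3=CC[C@@H]2C)C1=O | intermediate
15 | isopentylamine (3-methylbutan-1-amine) | CC(C)CCN | starting material
16 | nakijiquinone M, 2-hydroxy-5-[(3-methylbutyl)amino]-3-{[(1R,2S,8aS)-1,2,5,5-tetramethyl-1,2,3,5,6,7,8,8a-octahydronaphthalen-1-yl]methyl}cyclohexa-2,5-diene-1,4-dione | CC(C)CCNC1=CC(=O)C(O)=C(C[C@@]2(C)[C@@H]3CCCC(C)(C)C3=CC[C@@H]2C)C1=O | target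

**Step count**
Total: 10 steps. Longest linear sequence: 8 steps (steps 1, 2, 5, 6, 7, 8, 9, 10; the arene branch through steps 3 and 4 is equally long).

**Steps most likely to fail**

Step 5. The hindered ketone may bind the boron weakly and without the organising contact that a formyl hydrogen provides, so turnover may be slow and the enone faces poorly distinguished. The acid may also oligomerise the diene before cycloaddition.

Step 7. The benzylic alkoxide may resist electron transfer so that the carbinol returns unchanged, or over-reduction may cleave a methoxy group from the ring. The fallback sets out from carbinol 11. NaH, CS2 and MeI in THF should give the xanthate O-{[(1R,2S,8aR)-1,2,5,5-tetramethyl-1,2,3,5,6,7,8,8a-octahydronaphthalen-1-yl](2,3,5,6-tetramethoxyphenyl)methyl} S-methyl carbonodithioate F1. Bu3SnH with AIBN in toluene at 110 °C (Barton-McCombie deoxygenation through the benzylic radical) then returns to the route at 12.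

Step 6. Hydride delivery may stall at a carbonyl group buried between the quaternary carbon and the di-ortho-substituted ring. The fallback sets out from ketone 10 and reduces it in one pot with Li in NH3/THF followed by NH4Cl. This is the dissolving-metal reduction of an aryl ketone to its methylene compound, in which electron transfer forms the ketyl and then the alkoxide of 11, and the benzylic C–O bond is hydrogenolysed on protonation. It arrives directly at 12 and makes no new compound (F0).

**Further compounds**
F1 | step 7 | O-{[(1R,2S,8aR)-1,2,5,5-tetramethyl-1,2,3,5,6,7,8,8a-octahydronaphthalen-1-yl](2,3,5,6-tetramethoxyphenyl)methyl} S-methyl carbonodithioate | COc1cc(OC)c(OC)c(C(OC(=S)SC)[C@@]2(C)[C@@H]3CCCC(C)(C)C3=CC[C@@H]2C)c1OC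
F0 | step 6 | none | none
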